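A direct plan would build ring D on an aromatic ring B by a thermal aryl propargyl ether Claisen cascade (chromene aldehyde A1), hydrogenate the chromene alkene and O-methylate (chromane aldehyde A2),
condense A2 with the MOM ether of 2-hydroxy-4-methoxyacetophenone A3 to chalcone A4, shift ring B from C2 to C3 with Tl(NO3)3, close ring C with acid (chromane isoflavone A5) and end with a DDQ dehydrogenation.
Its weakest steps would be: the hydrogenation and the final DDQ re-dehydrogenation, two steps that add no complexity, the second an oxidation of the most precious material, needed only to hide the alkene from trivalent thallium;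
the oxidative 1,2-aryl shift, which would need a stoichiometric amount of a highly toxic thallium salt late in the route;
the Claisen cascade near 190 °C, whose choice between the two ortho positions of ring B would rest on a chelation bias alone.

**Plan of the new route**
The retrosynthesis cuts ring C at O1–C8a and C2–C3, then the C3–C1' bond together with the aromaticity of ring B, and last ring D back to cyclohexane-1,3-dione and 3-methylbut-2-enal.
Feature used: ring B is a resorcinol unit whose C2' oxygen is ortho to C1' and whose C3' and C4'–O already lie in ring D. As ketone 4, C2' is a carbonyl carbon and C1' its enolizable α-carbon, and the 6-alkylidenecyclohex-2-enone formed by aldol condensation is an isomer of the ortho-substituted phenol.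
Rings arise in the order D, B (as an arene), C; ring A is bought with fluorine in the place of its ring oxygen.
Ring D is fused to a symmetric dione, so no Claisen regiochemistry arises. Ring B aromatizes by isomerization, so no oxidant and no thallium meet the chromene alkene, which is never masked, and no protecting group is needed.

Key step: step 3

Remark: isoflavone numbering (O1, C2 to C8a, C1' to C6') is used for the target and chromene numbering for the ring B/D intermediates; glyoxal 6 is assumed to be kept as its hydrate and dried just before use, and enol 13 is drawn as its chelated Z form.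

Step 1
Reactants: 1 cyclohexane-1,3-dione; 2 3-methylbut-2-enal
Product: 4 2,2-dimethyl-7,8-dihydro-2H-chromen-5(6H)-one, via Knoevenagel adduct 3 (not isolated)
Conditions: ethylenediammonium diacetate (10 mol %), MeOH, rt to 50 °C
Reagents that add atoms: none
Why: Knoevenagel condensation at C2 of the symmetric dione gives 1-oxatriene 3, which closes ring D by oxa-6π electrocyclization (a formal [3+3] annulation); both carbonyl oxygens give the same product, so the ring fusion is fixed without any regiochemical choice, and no stereocentre is formed.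

Step 2
Reactants: 5 1-(2-fluoro-4-methoxyphenyl)ethan-1-one
Product: 6 2-(2-fluoro-4-methoxyphenyl)-2-oxoacetaldehyde
Conditions: SeO2 (1.2 equiv), 1,4-dioxane–H2O (30:1), 100 °C; hydrate dried by azeotropic distillation with toluene before use
Reagents that add atoms: selenium dioxide, O=[Se]=O
Why: Riley oxidation, in which SeO2 attacks the enol of the only enolizable position, the acetyl CH3, and takes it to the aldehyde, while the aryl fluoride and the methyl ether are inert; no stereocentre is formed.

Step 3
Reactants: 4 2,2-dimethyl-7,8-dihydro-2H-chromen-5(6H)-one; 6 2-(2-fluoro-4-methoxyphenyl)-2-oxoacetaldehyde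
Product: 11 1-(2-fluoro-4-methoxyphenyl)-2-(5-hydroxy-2,2-dimethyl-2H-chromen-6-yl)ethan-1-one, via lithium enolate 7 (not isolated), via lithium aldolate 8 (not isolated), via aldol mesylate 9 (not isolated), via enedione 10 (not isolated)
Conditions: 4, LiN(iPr)2 (1.05 equiv), THF, −78 °C; 6, −78 °C; MsCl (1.05 equiv), −78 to 0 °C; DBU (3 equiv), 0 to 40 °C; aq. NH4Cl work-up
Reagents that add atoms: none
Why: Kinetic deprotonation of vinylogous ester 4 at C6 gives the cross-conjugated enolate 7, which adds to the aldehyde carbon of 6; aldolate 8 is trapped as mesylate 9, DBU removes methanesulfonate by an E1cB elimination to enedione 10, and DBU then shifts the exocyclic C=C into the ring (deprotonation at C7, reprotonation at the exocyclic carbon, enolization of the resulting cyclohexa-2,5-dienone), so that 10, a 6-alkylidenecyclohex-2-enone, should end as its aromatic isomer 11. The closest known reaction type is the aldol condensation of cyclohex-2-enones and 3-alkoxycyclohex-2-enones with aldehydes followed by base-mediated isoaromatization of the 6-alkylidene enones to ortho-substituted phenols. No ring is closed: ring B turns aromatic by prototropy alone and ring D is carried through unchanged. The two stereocentres of 8 and 9 are erased by the elimination and the aromatization, and 11 has none, so no stereocontrol is needed. The selectivities needed are C6 against C8 deprotonation (kinetic conditions on the vinylogous ester), aldehyde against ketone addition (the glyoxal aldehyde is the far better acceptor and 6 has no α-hydrogen) and a single end point of the double-bond migration (every prototropic path ends in the phenolate, the thermodynamic sink). The step joins the ring A and ring B/D halves through C3–C1', creates ring B as an arene without an oxidant and frees the C5 oxygen exactly where the methyl ether is needed.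

Step 4
Reactants: 11 1-(2-fluoro-4-methoxyphenyl)-2-(5-hydroxy-2,2-dimethyl-2H-chromen-6-yl)ethan-1-one
Product: 12 1-(2-fluoro-4-methoxyphenyl)-2-(5-methoxy-2,2-dimethyl-2H-chromen-6-yl)ethan-1-one
Conditions: MeI (1.5 equiv), K2CO3 (1.5 equiv), acetone, rt to 40 °C
Reagents that add atoms: iodomethane, CI
Why: Williamson ether synthesis on the only OH group; the weak base leaves the ketone methylene unalkylated, the basic medium keeps the 2-hydroxybenzyl ketone from acid-catalysed cyclodehydration to a 2-arylbenzofuran, and the aryl fluoride is untouched at this temperature.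

Step 5
Reactants: 12 1-(2-fluoro-4-methoxyphenyl)-2-(5-methoxy-2,2-dimethyl-2H-chromen-6-yl)ethan-1-one
Product: 13 (Z)-1-(2-fluoro-4-methoxyphenyl)-3-hydroxy-2-(5-methoxy-2,2-dimethyl-2H-chromen-6-yl)prop-2-en-1-one
Conditions: NaH (3 equiv), HCO2Et (10 equiv), THF, 0 °C to rt; AcOH quench at 0 °C
Reagents that add atoms: ethyl formate, CCOC=O
Why: Crossed Claisen condensation (C-formylation) of the only enolizable position with the non-enolizable ethyl formate, driven by formation of the stabilized sodium enolate of the β-keto aldehyde, which the mild acid quench sets free as the chelated enol 13; no stereocentre is formed.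

Step 6
Reactants: 13 (Z)-1-(2-fluoro-4-methoxyphenyl)-3-hydroxy-2-(5-methoxy-2,2-dimethyl-2H-chromen-6-yl)prop-2-en-1-one
Product: 14 7-methoxy-3-(5-methoxy-2,2-dimethyl-2H-chromen-6-yl)-4H-chromen-4-one
Conditions: K2CO3 (2 equiv), DMF, 100 °C, N2
Reagents that add atoms: none
Why: Intramolecular nucleophilic aromatic substitution (addition–elimination), in which the enolate oxygen of 13, held cis to the aroyl group, attacks the fluorine-bearing carbon ortho to the ketone to form a six-membered ring, the charge of the Meisenheimer intermediate rests on the acyl-bearing carbon while the methoxy group is meta to the site of attack and does not oppose it, and loss of fluoride closes ring C as the last ring of the target, as known for chromones from 1-(2-fluoroaryl)-1,3-dicarbonyl enolates; no stereocentre is involved.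

**Compound list**
1 | cyclohexane-1,3-dione | O=C1CCCC(=O)C1 | starting material
2 | 3-methylbut-2-enal | CC(C)=CC=O | starting material
3 | 2-(3-methylbut-2-en-1-ylidene)cyclohexane-1,3-dione (Knoevenagel adduct, not isolated) | CC(C)=CC=C1C(=O)CCCC1=O | intermediate
4 | 2,2-dimethyl-7,8-dihydro-2H-chromen-5(6H)-one | CC1(C)C=CC2=C(O1)CCCC2=O | intermediate
5 | 1-(2-fluoro-4-methoxyphenyl)ethan-1-one | CC(=O)c1ccc(OC)cc1F | starting material
6 | 2-(2-fluoro-4-methoxyphenyl)-2-oxoacetaldehyde | O=CC(=O)c1ccc(OC)cc1F | intermediate
7 | lithium 2,2-dimethyl-7,8-dihydro-2H-chromen-5-olate (not isolated) | [Li+].[O-]C1=CCCC2=C1C=CC(C)(C)O2 | intermediate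
8 | lithium 1-(2,2-dimethyl-5-oxo-5,6,7,8-tetrahydro-2H-chromen-6-yl)-2-(2-fluoro-4-methoxyphenyl)-2-oxoethan-1-olate (racemic diastereomer mixture, not isolated) | [Li+].[O-]C(C(=O)c1ccc(OC)cc1F)C1CCC2=C(C=CC(C)(C)O2)C1=O | intermediate
9 | 1-(2,2-dimethyl-5-oxo-5,6,7,8-tetrahydro-2H-chromen-6-yl)-2-(2-fluoro-4-methoxyphenyl)-2-oxoethyl methanesulfonate (racemic diastereomer mixture, not isolated) | CS(=O)(=O)OC(C(=O)c1ccc(OC)cc1F)C1CCC2=C(C=CC(C)(C)O2)C1=O | intermediate
10 | (E)-6-[2-(2-fluoro-4-methoxyphenyl)-2-oxoethylidene]-2,2-dimethyl-7,8-dihydro-2H-chromen-5(6H)-one (E drawn, either isomer serves, not isolated) | O=C(/C=C1\CCC2=C(C=CC(C)(C)O2)C1=O)c1ccc(OC)cc1F | intermediate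
11 | 1-(2-fluoro-4-methoxyphenyl)-2-(5-hydroxy-2,2-dimethyl-2H-chromen-6-yl)ethan-1-one | COc1ccc(C(=O)Cc2ccc3OC(C)(C)C=Cc3c2O)c(F)c1 | intermediate
12 | 1-(2-fluoro-4-methoxyphenyl)-2-(5-methoxy-2,2-dimethyl-2H-chromen-6-yl)ethan-1-one | COc1ccc(C(=O)Cc2ccc3OC(C)(C)C=Cc3c2OC)c(F)c1 | intermediate
13 | (Z)-1-(2-fluoro-4-methoxyphenyl)-3-hydroxy-2-(5-methoxy-2,2-dimethyl-2H-chromen-6-yl)prop-2-en-1-one | O/C=C(\C(=O)c1ccc(OC)cc1F)c1ccc2OC(C)(C)C=Cc2c1OC | intermediate
14 | 7-methoxy-3-(5-methoxy-2,2-dimethyl-2H-chromen-6-yl)-4H-chromen-4-one | COc1ccc2c(=O)c(-c3ccc4c(c3OC)C=CC(C)(C)O4)coc2c1 | target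

**Step count and risks**
Total step count: 6. Longest linear sequence: 5 steps (step 1 or step 2, then steps 3 to 6).

Steps most likely to fail:

Step 3 (key step). The aldolate may revert by retro-aldol cleavage before it is trapped, the enolate may add in part to the ketone carbon of the glyoxal, and the electrophilic enedione may oligomerize before it aromatizes. Fallback, from 4 back to 11: 4 would be treated with LiN(iPr)2 and ClP(O)(OEt)2 to give diethyl 2,2-dimethyl-7,8-dihydro-2H-chromen-5-yl phosphate F1. More LiN(iPr)2 should then move the phosphoryl group from oxygen to C6 (1,3-phosphoryl migration) to give diethyl (2,2-dimethyl-5-oxo-5,6,7,8-tetrahydro-2H-chromen-6-yl)phosphonate F2. Horner–Wadsworth–Emmons olefination of F2 with 6 (LiCl, DBU, MeCN, rt) would give enedione 10 directly, with no aldol adduct that can revert and with tolerance of the glyoxal hydrate, and further DBU would isomerize 10 to 11.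

Step 6. The displacement of fluoride may be too slow, because the ketone is part of a delocalized enolate and activates the ring only weakly, so that deformylation of 13 back to 12 overtakes ring closure. Fallback, from 4 back to 14, with the ring A oxygen carried from the start: 1-(2-hydroxy-4-methoxyphenyl)ethan-1-one F3 would be silylated (NaH, iPr3SiCl, THF) to 1-{4-methoxy-2-[(triisopropylsilyl)oxy]phenyl}ethan-1-one F4 and oxidized with SeO2 to 2-{4-methoxy-2-[(triisopropylsilyl)oxy]phenyl}-2-oxoacetaldehyde F5. F5 would be joined with 4 under the conditions of step 3 to 2-(5-hydroxy-2,2-dimethyl-2H-chromen-6-yl)-1-{4-methoxy-2-[(triisopropylsilyl)oxy]phenyl}ethan-1-one F6, methylated (MeI, K2CO3, acetone) to 2-(5-methoxy-2,2-dimethyl-2H-chromen-6-yl)-1-{4-methoxy-2-[(triisopropylsilyl)oxy]phenyl}ethan-1-one F7 and desilylated (Bu4NF, AcOH, THF) to 1-(2-hydroxy-4-methoxyphenyl)-2-(5-methoxy-2,2-dimethyl-2H-chromen-6-yl)ethan-1-one F8. Heating F8 with N,N-dimethylformamide dimethyl acetal would close ring C through the O1–C2 bond in the classical deoxybenzoin manner to give 14.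

Step 5. The Claisen formylation is reversible and the methylene is flanked by two ortho-substituted aryl groups, so the equilibrium may stay on the side of 12, or 13 may lose its formyl group during work-up. Fallback, from 12 back to 13: heating 12 with N,N-dimethylformamide dimethyl acetal (toluene, 100 °C, methanol distilled off) should give, irreversibly, (E)-3-(dimethylamino)-1-(2-fluoro-4-methoxyphenyl)-2-(5-methoxy-2,2-dimethyl-2H-chromen-6-yl)prop-2-en-1-one F9, and brief hydrolysis with dilute aqueous HCl in THF at rt would give 13.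

**Further compounds**
F1 | step 3 | diethyl 2,2-dimethyl-7,8-dihydro-2H-chromen-5-yl phosphate | CCOP(=O)(OCC)OC1=CCCC2=C1C=CC(C)(C)O2
F2 | step 3 | diethyl (2,2-dimethyl-5-oxo-5,6,7,8-tetrahydro-2H-chromen-6-yl)phosphonate (racemic) | CCOP(=O)(OCC)C1CCC2=C(C=CC(C)(C)O2)C1=O
F3 | step 6 | 1-(2-hydroxy-4-methoxyphenyl)ethan-1-one | CC(=O)c1ccc(OC)cc1O
F4 | step 6 | 1-{4-methoxy-2-[(triisopropylsilyl)oxy]phenyl}ethan-1-one | CC(=O)c1ccc(OC)cc1O[Si](C(C)C)(C(C)C)C(C)C
F5 | step 6 | 2-{4-methoxy-2-[(triisopropylsilyl)oxy]phenyl}-2-oxoacetaldehyde | O=CC(=O)c1ccc(OC)cc1O[Si](C(C)C)(C(C)C)C(C)C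
F6 | step 6 | 2-(5-hydroxy-2,2-dimethyl-2H-chromen-6-yl)-1-{4-methoxy-2-[(triisopropylsilyl)oxy]phenyl}ethan-1-one | COc1ccc(C(=O)Cc2ccc3OC(C)(C)C=Cc3c2O)c(O[Si](C(C)C)(C(C)C)C(C)C)c1
F7 | step 6 | 2-(5-methoxy-2,2-dimethyl-2H-chromen-6-yl)-1-{4-methoxy-2-[(triisopropylsilyl)oxy]phenyl}ethan-1-one | COc1ccc(C(=O)Cc2ccc3OC(C)(C)C=Cc3c2OC)c(O[Si](C(C)C)(C(C)C)C(C)C)c1
F8 | step 6 | 1-(2-hydroxy-4-methoxyphenyl)-2-(5-methoxy-2,2-dimethyl-2H-chromen-6-yl)ethan-1-one | COc1ccc(C(=O)Cc2ccc3OC(C)(C)C=Cc3c2OC)c(O)c1
F9 | step 5 | (E)-3-(dimethylamino)-1-(2-fluoro-4-methoxyphenyl)-2-(5-methoxy-2,2-dimethyl-2H-chromen-6-yl)prop-2-en-1-one | CN(C)/C=C(/C(=O)c1ccc(OC)cc1F)c1ccc2OC(C)(C)C=Cc2c1OC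
A1 | direct plan | 5-hydroxy-2,2-dimethyl-2H-chromene-6-carbaldehyde | O=Cc1ccc2OC(C)(C)C=Cc2c1O
A2 | direct plan | 5-methoxy-2,2-dimethylchroman-6-carbaldehyde | O=Cc1ccc2OC(C)(C)CCc2c1OC
A3 | direct plan | 1-[4-methoxy-2-(methoxymethoxy)phenyl]ethan-1-one | CC(=O)c1ccc(OC)cc1OCOC
A4 | direct plan | (E)-1-[4-methoxy-2-(methoxymethoxy)phenyl]-3-(5-methoxy-2,2-dimethylchroman-6-yl)prop-2-en-1-one | COCOc1cc(OC)ccc1C(=O)/C=C/c1ccc2OC(C)(C)CCc2c1OC
A5 | direct plan | 7-methoxy-3-(5-methoxy-2,2-dimethylchroman-6-yl)-4H-chromen-4-one | COc1ccc2c(=O)c(-c3ccc4OC(C)(C)CCc4c3OC)coc2c1
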